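Mitorubrinic acid 21 ⇐ acidolysis of the tert-butyl ester and two MOM ethers of 20 ⇐ acylation of the tertiary C7 hydroxyl of azaphilone alcohol 15 with the protected orsellinoyl chloride 19; the arene ring comes intact from orsellinic acid.
15 ⇐ acyclic formyl enynone 13: ring A (carbocycle C4a–C5–C6–C7–C8–C8a) closes first, by a Claisen-type bond between C8 and C8a, and ring B (pyran O2–C1–C8a–C4a–C4–C3) second, in the same flask, by 6-endo addition of the C1 enol oxygen to the alkyne carbon C3.
Enabling feature: C7 is the only stereocentre, a quaternary carbinol between the ring A carbonyls C6 and C8, and ring A is a blocked resorcinol whose two halves differ only in that C8a carries C1–O2. C8a is the central carbon of a 1,3-dicarbonyl unit (C1 formyl, C8 keto), so (S)-lactic acid can supply C7 with its carboxyl as C8, held in a tert-butyl dioxolanone that serves as chiral memory, protecting group and acyl donor; no oxidative dearomatisation is needed.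
13 ⇐ ynone 7 + enyne ester 11 (palladium-catalysed hydroalkynylation brings in C3, C4 and the acrylate and sets the C4a=C5 geometry), then acetal hydrolysis; 7 ⇐ dioxolanone 3 + ynal 5 (aldol with retention at C7, oxidation); 3 ⇐ (S)-lactic acid + pivalaldehyde.

Key step: step 9

Remark (assumptions): isochromene numbering is used for the core; 13 and 14 are tautomeric mixtures written as one tautomer each; 4,4-diethoxybut-1-yne (4) is taken as a purchasable acetal of but-3-ynal.

Step 1
Reactants: 1 (S)-lactic acid; 2 pivalaldehyde (2,2-dimethylpropanal)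
Product: 3 dioxolanone (2S,5S)-2-tert-butyl-5-methyl-1,3-dioxolan-4-one (cis)
Conditions: TsOH·H2O (cat.), H2SO4 (cat.), pentane, reflux with azeotropic removal of water; cis isomer crystallised from pentane/Et2O, −78 °C
Reagents that add atoms: none
Why: Acid-catalysed acetalisation of the α-hydroxy acid under thermodynamic control should favour the cis acetal, whose new acetal centre (2S) is set by the lactic acid centre and later relays that configuration (self-regeneration of stereocentres).

Step 2
Reactants: 4 alkyne 4,4-diethoxybut-1-yne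
Product: 5 ynal 5,5-diethoxypent-2-ynal
Conditions: n-BuLi, THF, −78 °C; DMF, −78 → 0 °C; inverse quench into aq. KH2PO4
Reagents that add atoms: N,N-dimethylformamide (DMF), CN(C)C=O
Why: Formylation of the lithium acetylide with DMF is a standard ynal synthesis, and the buffered inverse quench should release the aldehyde without touching the diethyl acetal.

Step 3
Reactants: 3 dioxolanone (2S,5S)-2-tert-butyl-5-methyl-1,3-dioxolan-4-one; 5 ynal 5,5-diethoxypent-2-ynal
Product: 6 aldol adduct (2S,5R)-2-tert-butyl-5-[(1RS)-5,5-diethoxy-1-hydroxypent-2-yn-1-yl]-5-methyl-1,3-dioxolan-4-one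
Conditions: LiN(i-Pr)2 (LDA), THF, −78 °C; then 5, −78 °C; AcOH, −78 °C → rt
Reagents that add atoms: none
Why: Aldol addition of the lithium enolate of 3, in which the aldehyde should approach anti to the tert-butyl group so that the new quaternary centre (the future C7) forms with overall retention of the lactic acid configuration, while the carbinol centre forms as a mixture that step 4 erases.

Step 4
Reactants: 6 aldol adduct
Product: 7 ynone (2S,5R)-2-tert-butyl-5-(5,5-diethoxypent-2-ynoyl)-5-methyl-1,3-dioxolan-4-one
Conditions: Dess–Martin periodinane, pyridine, CH2Cl2, 0 °C → rt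
Reagents that add atoms: none
Why: Dess–Martin oxidation of the propargylic alcohol to the ynone runs under buffered non-basic conditions that should leave both acetals and the non-enolisable quaternary centre untouched.

Step 5
Reactants: 8 aldehyde 3-(trimethylsilyl)prop-2-ynal; 9 ylide tert-butyl 2-(triphenyl-λ5-phosphanylidene)acetate
Product: 10 silyl enyne ester tert-butyl (2E)-5-(trimethylsilyl)pent-2-en-4-ynoate
Conditions: CH2Cl2, 0 °C → rt
Reagents that add atoms: none
Why: Wittig olefination with a stabilised ylide should deliver the (E)-enoate.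

Step 6
Reactants: 10 silyl enyne ester
Product: 11 enyne ester tert-butyl (2E)-pent-2-en-4-ynoate
Conditions: K2CO3 (0.1 equiv), MeOH, 0 °C
Reagents that add atoms: none
Why: Base-catalysed methanolysis of the alkynyl–silicon bond (protodesilylation) should free the terminal alkyne while the tert-butyl ester stays intact.

Step 7
Reactants: 7 ynone; 11 enyne ester
Product: 12 enynone acetal tert-butyl (2E,6E)-8-[(2S,4R)-2-tert-butyl-4-methyl-5-oxo-1,3-dioxolan-4-yl]-6-(2,2-diethoxyethyl)-8-oxoocta-2,6-dien-4-ynoate
Conditions: Pd(OAc)2 (5 mol %), tris(2,6-dimethoxyphenyl)phosphine (5 mol %), 11 (2 equiv), toluene, rt; chromatography to remove palladium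
Reagents that add atoms: none
Why: Palladium-catalysed donor–acceptor alkyne cross-coupling (hydroalkynylation of an ynone), in which the alkynylpalladium from 11 should add syn across the electron-poor triple bond of 7 with the alkynyl group at the β-carbon, so that after protonolysis the CH2CH(OEt)2 arm (future C8a–C1) sits cis to the ketone (6E).

Step 8
Reactants: 12 enynone acetal
Product: 13 formyl enynone tert-butyl (2E,6E)-8-[(2S,4R)-2-tert-butyl-4-methyl-5-oxo-1,3-dioxolan-4-yl]-8-oxo-6-(2-oxoethyl)octa-2,6-dien-4-ynoate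
Conditions: AcOH/THF/H2O (3:1:1), 35 °C; crude product freed of acid and used at once
Reagents that add atoms: water, O
Why: Acid-catalysed acetal hydrolysis should cleave the acyclic diethyl acetal much faster than the dioxolanone acylal or the tert-butyl ester, giving the aldehyde together with its conjugated dienol and 2H-pyran-2-ol forms.

Step 9
Reactants: 13 formyl enynone
Product: 15 azaphilone alcohol tert-butyl (2E)-3-[(7R)-7-hydroxy-7-methyl-6,8-dioxo-7,8-dihydro-6H-isochromen-3-yl]prop-2-enoate, via vinylogous acid 14 (not isolated)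
Conditions: DBU (2 equiv), MeCN, 0 °C → rt, no metal salts; then aq. KH2PO4/K2HPO4 buffer (pH 7), CuI (10 mol %), rt
Reagents that add atoms: none
Why: Proposed new method: DBU converts 13 into its delocalised glutaconaldehyde-type enolate (O–C1–C8a–C4a–C5–C6–O), whose carbon C8a attacks the acetal-ester carbonyl C8 of the dioxolanone; the tetrahedral intermediate expels the hemiacetal alkoxide, which loses pivalaldehyde to unveil the C7 hydroxyl, and immediate deprotonation of the very acidic 2-formyl-1,3-dione 14 should make formation of the C8–C8a bond irreversible. The closest known reaction types are the Claisen (Dieckmann-type) cyclisation of polycarbonyl enolates onto esters that gives 2-acylcyclohexane-1,3-diones, nucleophilic acyl substitution at 2-tert-butyl-1,3-dioxolan-4-ones with loss of pivalaldehyde, and the CuI-catalysed cycloisomerisation of alkynyl-substituted vinylogous acids of type 14 to azaphilones. Ring A closes in the 6-(enolendo)-exo-trig mode at C8, and after buffering ring B closes by 6-endo-dig addition of the C1 enol oxygen to the CuI-activated alkyne carbon C3, the 5-exo alternative leading to a strained alkylidene dihydrofuran without the vinylogous ester stabilisation of the pyran. No stereocentre is formed: C7 is the quaternary lactic acid carbon, it cannot epimerise, and its configuration in 15 follows only from the constitutional fact that the former carboxyl carbon becomes C8 and bonds to the ring carbon that bears C1, while the ketone carbon C6 stays attached to C5. The step needs carbon acylation at C8a to precede any oxygen cyclisation onto the alkyne and to beat other acylation sites: the first is secured by keeping the Claisen stage free of metal salts, so that the alkyne next to the electron-rich enolate is not activated, the second by ring size, since attack through the enolate oxygens or through C5 would need an eight- or a four-membered ring. The (6E) geometry from step 7 places C8a cis to the C6 carbonyl, and rotation about the C5–C6 bond of the delocalised anion brings C8 within reach of C8a.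

Step 10
Reactants: 16 orsellinic acid (2,4-dihydroxy-6-methylbenzoic acid)
Product: 17 tris-MOM derivative methoxymethyl 2,4-bis(methoxymethoxy)-6-methylbenzoate
Conditions: NaH, DMF, 0 °C; MOMCl (3.5 equiv), 0 °C → rt
Reagents that add atoms: chloromethyl methyl ether (MOMCl), COCCl
Why: Williamson-type O-alkylation of the carboxylate and both phenoxides with the chloromethyl ether should give the fully protected ester.

Step 11
Reactants: 17 tris-MOM derivative
Product: 18 acid 2,4-bis(methoxymethoxy)-6-methylbenzoic acid
Conditions: LiOH, THF/H2O, 0 °C → rt; then 1 M HCl to pH 4, 0 °C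
Reagents that add atoms: lithium hydroxide, [Li+].[OH-]
Why: Saponification should cleave only the methoxymethyl ester, an activated acetal ester, while the aryl MOM ethers are stable to base.

Step 12
Reactants: 15 azaphilone alcohol; 18 acid 2,4-bis(methoxymethoxy)-6-methylbenzoic acid
Product: 20 protected ester tert-butyl (2E)-3-[(7R)-7-{[2,4-bis(methoxymethoxy)-6-methylbenzoyl]oxy}-7-methyl-6,8-dioxo-7,8-dihydro-6H-isochromen-3-yl]prop-2-enoate, via acid chloride 19 (not isolated)
Conditions: 18, 1-chloro-N,N,2-trimethylprop-1-en-1-amine, CH2Cl2, 0 °C → rt; then 15, Et3N, DMAP (0.3 equiv), CH2Cl2, 0 °C → rt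
Reagents that add atoms: none
Why: Neutral acid chloride formation with the α-chloroenamine followed by DMAP-catalysed acylation (nucleophilic acyl substitution) of the tertiary C7 hydroxyl, the only nucleophile in 15, should give the ester without touching the stereocentre.

Step 13
Reactants: 20 protected ester
Product: 21 mitorubrinic acid
Conditions: TFA/CH2Cl2 (1:3), H2O (5 equiv), 0 °C → rt
Reagents that add atoms: none
Why: Acidolysis with TFA should remove the tert-butyl ester by way of the tert-butyl cation and both aryl methoxymethyl acetals in one operation, conditions that the azaphilone core and the hindered aryl ester are expected to survive.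

Compound list
1 | (S)-lactic acid, (2S)-2-hydroxypropanoic acid | C[C@H](O)C(=O)O | starting material
2 | pivalaldehyde, 2,2-dimethylpropanal | CC(C)(C)C=O | starting material
3 | (2S,5S)-2-tert-butyl-5-methyl-1,3-dioxolan-4-one (cis) | C[C@@H]1O[C@H](C(C)(C)C)OC1=O | intermediate
4 | 4,4-diethoxybut-1-yne | C#CCC(OCC)OCC | starting material
5 | 5,5-diethoxypent-2-ynal | O=CC#CCC(OCC)OCC | intermediate
6 | (2S,5R)-2-tert-butyl-5-[(1RS)-5,5-diethoxy-1-hydroxypent-2-yn-1-yl]-5-methyl-1,3-dioxolan-4-one (both carbinol epimers) | C[C@]1(C(O)C#CCC(OCC)OCC)O[C@H](C(C)(C)C)OC1=O | intermediate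
7 | (2S,5R)-2-tert-butyl-5-(5,5-diethoxypent-2-ynoyl)-5-methyl-1,3-dioxolan-4-one | C[C@]1(C(=O)C#CCC(OCC)OCC)O[C@H](C(C)(C)C)OC1=O | intermediate
8 | 3-(trimethylsilyl)prop-2-ynal | C[Si](C)(C)C#CC=O | starting material
9 | tert-butyl 2-(triphenyl-λ5-phosphanylidene)acetate | CC(C)(C)OC(=O)C=P(c1ccccc1)(c1ccccc1)c1ccccc1 | starting material
10 | tert-butyl (2E)-5-(trimethylsilyl)pent-2-en-4-ynoate | CC(C)(C)OC(=O)/C=C/C#C[Si](C)(C)C | intermediate
11 | tert-butyl (2E)-pent-2-en-4-ynoate | CC(C)(C)OC(=O)/C=C/C#C | intermediate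
12 | tert-butyl (2E,6E)-8-[(2S,4R)-2-tert-butyl-4-methyl-5-oxo-1,3-dioxolan-4-yl]-6-(2,2-diethoxyethyl)-8-oxoocta-2,6-dien-4-ynoate | C[C@]1(C(=O)/C=C(CC(OCC)OCC)/C#C/C=C/C(=O)OC(C)(C)C)O[C@H](C(C)(C)C)OC1=O | intermediate
13 | tert-butyl (2E,6E)-8-[(2S,4R)-2-tert-butyl-4-methyl-5-oxo-1,3-dioxolan-4-yl]-8-oxo-6-(2-oxoethyl)octa-2,6-dien-4-ynoate (aldehyde tautomer) | C[C@]1(C(=O)/C=C(CC=O)/C#C/C=C/C(=O)OC(C)(C)C)O[C@H](C(C)(C)C)OC1=O | intermediate
14 | tert-butyl (2E)-5-[(4R)-4-hydroxy-6-(hydroxymethylidene)-4-methyl-3,5-dioxocyclohex-1-en-1-yl]pent-2-en-4-ynoate (vinylogous acid, hydroxymethylidene tautomer, enol geometry not defined) | C[C@@]1(O)C(=O)C=C(C#C/C=C/C(=O)OC(C)(C)C)C(=CO)C1=O | intermediate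
15 | tert-butyl (2E)-3-[(7R)-7-hydroxy-7-methyl-6,8-dioxo-7,8-dihydro-6H-isochromen-3-yl]prop-2-enoate | O[C@]1(C)C(=O)C=C2C=C(/C=C/C(=O)OC(C)(C)C)OC=C2C1=O | intermediate
16 | orsellinic acid, 2,4-dihydroxy-6-methylbenzoic acid | Cc1cc(O)cc(O)c1C(=O)O | starting material
17 | methoxymethyl 2,4-bis(methoxymethoxy)-6-methylbenzoate | Cc1cc(OCOC)cc(OCOC)c1C(=O)OCOC | intermediate
18 | 2,4-bis(methoxymethoxy)-6-methylbenzoic acid | Cc1cc(OCOC)cc(OCOC)c1C(=O)O | intermediate
19 | 2,4-bis(methoxymethoxy)-6-methylbenzoyl chloride | Cc1cc(OCOC)cc(OCOC)c1C(=O)Cl | intermediate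
20 | tert-butyl (2E)-3-[(7R)-7-{[2,4-bis(methoxymethoxy)-6-methylbenzoyl]oxy}-7-methyl-6,8-dioxo-7,8-dihydro-6H-isochromen-3-yl]prop-2-enoate | Cc1cc(OCOC)cc(OCOC)c1C(=O)O[C@]1(C)C(=O)C=C2C=C(/C=C/C(=O)OC(C)(C)C)OC=C2C1=O | intermediate
21 | mitorubrinic acid, (2E)-3-[(7R)-7-[(2,4-dihydroxy-6-methylbenzoyl)oxy]-7-methyl-6,8-dioxo-7,8-dihydro-6H-isochromen-3-yl]prop-2-enoic acid | Cc1cc(O)cc(O)c1C(=O)O[C@]1(C)C(=O)C=C2C=C(/C=C/C(=O)O)OC=C2C1=O | target

Total step count: 13.
Longest linear sequence: 8 steps from (S)-lactic acid (steps 1, 3, 4, 7, 8, 9, 12, 13).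

Steps most likely to fail

Step 9 (Proposed new method). The stabilised enolate may acylate so slowly that oxygen cyclisation onto the alkyne (ring B before ring A) or base-induced breakdown of the dioxolanone overtakes C8–C8a bond formation. The fallback uses known chemistry and sets out from 13. Treatment with Mg(OMe)2 in MeOH first opens the dioxolanone by methanolysis, the standard cleavage of such acetal lactones with release of pivalaldehyde, to give 10-tert-butyl 1-methyl (2R,4E,8E)-2-hydroxy-2-methyl-3-oxo-5-(2-oxoethyl)deca-4,8-dien-6-ynedioate F1. On warming, its magnesium-chelated enolate should undergo the classical Claisen (Dieckmann) cyclisation of a polycarbonyl methyl ester. Acidification rejoins the route at 14, which CuI in buffered MeCN cyclises to 15 as in step 9.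

Step 7. Homo-coupling of the activated donor alkyne or phosphine-induced isomerisation of the ynone may outrun the cross-addition. The fallback sets out from 7. Anti-hydroiodination (LiI, AcOH, MeCN, rt) should give (2S,5R)-2-tert-butyl-5-[(2Z)-5,5-diethoxy-3-iodopent-2-enoyl]-5-methyl-1,3-dioxolan-4-one F2. Sonogashira coupling with 11 (Pd(PPh3)2Cl2, CuI, i-Pr2NH, THF) then gives tert-butyl (2E,6Z)-8-[(2S,4R)-2-tert-butyl-4-methyl-5-oxo-1,3-dioxolan-4-yl]-6-(2,2-diethoxyethyl)-8-oxoocta-2,6-dien-4-ynoate F3. Acetal hydrolysis as in step 8 gives tert-butyl (2E,6Z)-8-[(2S,4R)-2-tert-butyl-4-methyl-5-oxo-1,3-dioxolan-4-yl]-8-oxo-6-(2-oxoethyl)octa-2,6-dien-4-ynoate F4. The delocalised enolate of step 9 can rotate about the C4a–C5 bond, so F4 is submitted to the conditions of step 9 and the route is rejoined at 15.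

Step 12. Acylation of the hindered tertiary hydroxyl by the di-ortho-substituted aroyl chloride may be so slow that amine-induced decomposition of the azaphilone competes. The fallback sets out from 16 and 15. Orsellinic acid is converted (acetone, TFAA, TFA) into 7-hydroxy-2,2,5-trimethyl-4H-1,3-benzodioxin-4-one F5 and then (MOMCl, i-Pr2NEt, CH2Cl2) into 7-(methoxymethoxy)-2,2,5-trimethyl-4H-1,3-benzodioxin-4-one F6. The sodium alkoxide of 15 (NaN(SiMe3)2, THF, −78 °C) opens F6 at its ester carbonyl with loss of acetone; this transesterification of a benzodioxinone is an established route to hindered salicylates. It should give tert-butyl (2E)-3-[(7R)-7-{[2-hydroxy-4-(methoxymethoxy)-6-methylbenzoyl]oxy}-7-methyl-6,8-dioxo-7,8-dihydro-6H-isochromen-3-yl]prop-2-enoate F7. TFA as in step 13 then removes the tert-butyl and MOM groups and rejoins the route at 21.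

Further compounds
F1 | step 9 | 10-tert-butyl 1-methyl (2R,4E,8E)-2-hydroxy-2-methyl-3-oxo-5-(2-oxoethyl)deca-4,8-dien-6-ynedioate | COC(=O)[C@](C)(O)C(=O)/C=C(CC=O)/C#C/C=C/C(=O)OC(C)(C)C
F2 | step 7 | (2S,5R)-2-tert-butyl-5-[(2Z)-5,5-diethoxy-3-iodopent-2-enoyl]-5-methyl-1,3-dioxolan-4-one | C[C@]1(C(=O)/C=C(\I)CC(OCC)OCC)O[C@H](C(C)(C)C)OC1=O
F3 | step 7 | tert-butyl (2E,6Z)-8-[(2S,4R)-2-tert-butyl-4-methyl-5-oxo-1,3-dioxolan-4-yl]-6-(2,2-diethoxyethyl)-8-oxoocta-2,6-dien-4-ynoate | C[C@]1(C(=O)/C=C(CC(OCC)OCC)\C#C/C=C/C(=O)OC(C)(C)C)O[C@H](C(C)(C)C)OC1=O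
F4 | step 7 | tert-butyl (2E,6Z)-8-[(2S,4R)-2-tert-butyl-4-methyl-5-oxo-1,3-dioxolan-4-yl]-8-oxo-6-(2-oxoethyl)octa-2,6-dien-4-ynoate | C[C@]1(C(=O)/C=C(CC=O)\C#C/C=C/C(=O)OC(C)(C)C)O[C@H](C(C)(C)C)OC1=O
F5 | step 12 | 7-hydroxy-2,2,5-trimethyl-4H-1,3-benzodioxin-4-one | Cc1cc(O)cc2OC(C)(C)OC(=O)c12
F6 | step 12 | 7-(methoxymethoxy)-2,2,5-trimethyl-4H-1,3-benzodioxin-4-one | Cc1cc(OCOC)cc2OC(C)(C)OC(=O)c12
F7 | step 12 | tert-butyl (2E)-3-[(7R)-7-{[2-hydroxy-4-(methoxymethoxy)-6-methylbenzoyl]oxy}-7-methyl-6,8-dioxo-7,8-dihydro-6H-isochromen-3-yl]prop-2-enoate | Cc1cc(OCOC)cc(O)c1C(=O)O[C@]1(C)C(=O)C=C2C=C(/C=C/C(=O)OC(C)(C)C)OC=C2C1=O
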